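The south run, 0.028 M of G against 0.10 M of L, holds D near 57.2 % of the L charged. The north-west run, with 0.044 M of G, holds it near 43.5 %.

all flasks: L 0.10 M (fed, over 10 min)
- south: G 0.028 M; run made earlier
- north-west: G 0.044 M; run made earlier
- flask: G 0.0200 M; time 2.5 h

| run | time / h | D / % |
|---|---|---|
| south | 0.200 | 59 |
| south | 0.500 | 55 |
| south | 1.00 | 55 |
| south | 2.50 | 60 |
| north-west | 0.200 | 45 |
| north-west | 0.500 | 45 |
| north-west | 1.00 | 42 |
| north-west | 2.50 | 42 |

(scatter of a reading: 1.5 percentage points)

- at 2.5 h, what has stopped the reaction, if anything has (forward and back rates have come level / all of L has reacted / it is still moving)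
- D at 2.5 h, in percent of the L charged
- amount of D if the flask were left three thousand times as long, in percent of the L charged

- the analysis behind the earlier runs scatters by 1.5 percentage points, standard deviation
- the reaction counts as stopped when no species that holds the L changes by six tenths of a point or more over the second half of the time

Both runs are flat within the scatter from the first reading, so they call for a count of turnovers, not a rate. Suppose each G takes away one L. G then claims 28.0 % of the L in the south run and 44.0 % in the north-west run. D is then 79.5 % and 77.7 % of the L left over, equal within the scatter. Their mean, 78.6 %, is the free yield φ, the part of the L not taken by G that stands as D.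

In the flask G claims 20.0 % of the L, so D = φ(1 − G/L), with G and L the charges, gives 62.9 %. A fixed share could mean branching or a balance, but this reckoning takes the balance, so D stays at that value with some L still standing.

The forecast differs on the end, naming all of L has reacted, and it puts D higher, at 65 % at 2.5 h and 65 % on the long question: “L is used up, so D should stay put”.

The flask gives 63.8 % at 2.5 h and 63.8 % on the long question, and its end is forward and back rates have come level.

    L ⇌ Z (K = 2.30, k = 0.0170 s⁻¹)
    L + G → J (k = 4.10 M⁻¹ s⁻¹)
    L ⇌ D (K = 13.0, k = 0.0530 s⁻¹)

In the flask G, the limiting reagent, is down to 0 % of its charge at 2.5 h, and J stands at 20.0 % of the L charged, as counted. L stays at 4.91 % because D goes back to L: the same flask without that back reaction converts 100 % of L, against 95.1 %. So φ, read off scattered runs, stands for the share of D in a balance. In the neighbour flask with 0.060 M of L and the same G charge, φ gives 52.4 %, and that flask holds 53.2 %.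

(Readings and results are calculated for substances that don't exist, and the scatter is random.)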